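**Retrosynthetic overview**
- The 3-hydroxy-3-methylbutyl chain comes from Mukaiyama hydration of a C5 prenyl group, placed by an aromatic Claisen rearrangement from the C4 oxygen (C5 is the only free ortho position); benzyl ethers come off last.
- The 2-aryl-3-formylbenzofuran is not made by alkyne cyclization followed by formylation. The key step is an oxidative 1,2-aryl shift of a chalcone, which puts the phloroglucinol ring on the α-carbon and turns the β-carbon into the masked C3 aldehyde.
- Acid in HFIP then closes the furan onto the aryl ketone. Ring B is symmetric (2,6-bis-MOM, 4-OMe), so both phenols give the same benzofuran, and the unused one becomes the C4 hydroxyl.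
- The chalcone comes from a Claisen–Schmidt condensation of 4-methoxy-2,6-bis(methoxymethoxy)benzaldehyde (directed metalation and formylation of bis-MOM 5-methoxyresorcinol) with 2',4'-bis(benzyloxy)acetophenone.
- Ring order: both benzene rings are bought; the furan is the only ring formed (step 5).

Assumption: the target has no stereocentre and no stereogenic double bond, so it is achiral and needs no stereocontrol; the racemic sp3 centres that appear on the way are all destroyed again.

**Route**

Step 1
Reactants: 1 5-methoxyresorcinol (5-methoxybenzene-1,3-diol)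
Product: 2 1-methoxy-3,5-bis(methoxymethoxy)benzene
Conditions: NaH (2.5 equiv), MOMCl (2.4 equiv), DMF, 0 °C to rt
Reagents that add atoms: chloromethyl methyl ether (MOMCl), COCCl
Why: Williamson-type O-alkylation of both phenoxides gives the bis-MOM ether, whose acetal oxygens are acid-labile protecting groups and strong ortho-directing groups for step 2.

Step 2
Reactants: 2 1-methoxy-3,5-bis(methoxymethoxy)benzene
Product: 4 4-methoxy-2,6-bis(methoxymethoxy)benzaldehyde, via aryllithium 3 (not isolated)
Conditions: n-BuLi (1.2 equiv), THF, 0 °C, 1 h; then DMF (2 equiv), 0 °C to rt; H2O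
Reagents that add atoms: N,N-dimethylformamide, CN(C)C=O
Why: Directed ortho-metalation, in which the C–H flanked by the two OMOM groups is lithiated preferentially through cooperative chelation of n-BuLi, followed by formylation of the aryllithium with DMF.

Step 3
Reactants: 4 4-methoxy-2,6-bis(methoxymethoxy)benzaldehyde; 5 1-[2,4-bis(benzyloxy)phenyl]ethan-1-one
Product: 7 (E)-1-[2,4-bis(benzyloxy)phenyl]-3-[4-methoxy-2,6-bis(methoxymethoxy)phenyl]prop-2-en-1-one, via aldol adduct 6 (not isolated)
Conditions: KOH (50% aq, excess), EtOH/THF, rt to 50 °C, 24–48 h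
Reagents that add atoms: none
Why: Claisen–Schmidt (crossed aldol) condensation of a non-enolizable aldehyde with a methyl ketone, where E1cB dehydration of the aldol gives the thermodynamic E-enone and the MOM and benzyl ethers are stable to base.

Step 4
Reactants: 7 (E)-1-[2,4-bis(benzyloxy)phenyl]-3-[4-methoxy-2,6-bis(methoxymethoxy)phenyl]prop-2-en-1-one
Product: 8 1-[2,4-bis(benzyloxy)phenyl]-3,3-dimethoxy-2-[4-methoxy-2,6-bis(methoxymethoxy)phenyl]propan-1-one (racemic)
Conditions: Tl(NO3)3·3H2O (1.2 equiv), MeOH/HC(OMe)3 3:1, rt, 2–4 h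
Reagents that add atoms: methanol, CO
Why: Oxidative 1,2-aryl migration of a chalcone (the Tl(NO3)3 rearrangement used for isoflavones), in which methoxythallation places trivalent thallium on the α-carbon, the electron-rich ring B shifts from Cβ to Cα as monovalent thallium leaves, and methanol traps the oxocarbenium ion so that the old β-carbon becomes the masked C3 aldehyde; the new stereocentre is racemic and is erased in step 5.

Step 5
Reactants: 8 1-[2,4-bis(benzyloxy)phenyl]-3,3-dimethoxy-2-[4-methoxy-2,6-bis(methoxymethoxy)phenyl]propan-1-one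
Product: 10 2-[2,4-bis(benzyloxy)phenyl]-4-hydroxy-6-methoxy-1-benzofuran-3-carbaldehyde, via cyclic methyl acetal 9 (not isolated)
Conditions: p-TsOH·H2O (1.0 equiv), (CF3)2CHOH, rt, 1–3 h
Reagents that add atoms: none
Why: Acid-mediated MOM cleavage, acetal exchange and cyclodehydration cascade known for rearranged 2-hydroxychalcones, in which a freed phenol first closes on the oxocarbenium ion to give 9, and in strongly ionizing HFIP this reopens so that the phenol adds to the protonated aryl ketone and loss of water then methanol aromatizes the furan with the acetal carbon left as the 3-formyl group; ring B is symmetric, so both phenols give the same benzofuran and the other one becomes the C4 hydroxyl.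

Step 6
Reactants: 11 2-methylbut-3-en-2-ol
Product: 13 methyl 2-methylbut-3-en-2-yl carbonate, via lithium alkoxide 12 (not isolated)
Conditions: n-BuLi (1.05 equiv), THF, −78 °C; then ClCO2Me (1.1 equiv), −78 °C to rt
Reagents that add atoms: methyl chloroformate, COC(=O)Cl
Why: O-acylation of a tertiary lithium alkoxide by a chloroformate, the standard preparation of a tertiary allylic carbonate for palladium allylation.

Step 7
Reactants: 10 2-[2,4-bis(benzyloxy)phenyl]-4-hydroxy-6-methoxy-1-benzofuran-3-carbaldehyde; 13 methyl 2-methylbut-3-en-2-yl carbonate (2 equiv)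
Product: 14 2-[2,4-bis(benzyloxy)phenyl]-6-methoxy-4-[(2-methylbut-3-en-2-yl)oxy]-1-benzofuran-3-carbaldehyde
Conditions: Pd(PPh3)4 (5 mol%), THF, 0 °C to rt
Reagents that add atoms: none
Why: Tsuji–Trost O-allylation, in which zerovalent palladium ionizes the carbonate to the 1,1-dimethyl-π-allyl complex with loss of CO2, the released methoxide deprotonates the only free phenol, and with PPh3 ligands at low temperature the phenoxide attacks the more substituted allyl terminus to give the tertiary ether kinetically.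

Step 8
Reactants: 14 2-[2,4-bis(benzyloxy)phenyl]-6-methoxy-4-[(2-methylbut-3-en-2-yl)oxy]-1-benzofuran-3-carbaldehyde
Product: 16 2-[2,4-bis(benzyloxy)phenyl]-4-hydroxy-6-methoxy-5-(3-methylbut-2-en-1-yl)-1-benzofuran-3-carbaldehyde, via cyclohexadienone 15 (not isolated)
Conditions: toluene, 120 °C, sealed tube, 12 h
Reagents that add atoms: none
Why: Aromatic Claisen rearrangement ([3,3]-sigmatropic shift through a chair transition state), which can deliver only to C5 because the other ortho position is the ring-fusion carbon C3a, and whose allylic transposition converts the 1,1-dimethylallyl group into the linear prenyl group before dienone 15 tautomerizes to the phenol.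

Step 9
Reactants: 16 2-[2,4-bis(benzyloxy)phenyl]-4-hydroxy-6-methoxy-5-(3-methylbut-2-en-1-yl)-1-benzofuran-3-carbaldehyde
Product: 17 2-[2,4-bis(benzyloxy)phenyl]-4-hydroxy-5-(3-hydroxy-3-methylbutyl)-6-methoxy-1-benzofuran-3-carbaldehyde
Conditions: Co(acac)2 (20 mol%), PhSiH3 (2.5 equiv), O2 (1 atm), THF/i-PrOH, rt
Reagents that add atoms: dioxygen, O=O
Why: Mukaiyama hydration (cobalt hydride hydrogen-atom transfer), in which the hydrogen atom adds to the less substituted alkene carbon, the tertiary radical is trapped by O2 and the peroxide is reduced by the silane to the Markovnikov tertiary alcohol, under neutral conditions that leave the conjugated aldehyde, the benzyl ethers and the furan alone and cannot close a chroman.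

Step 10
Reactants: 17 2-[2,4-bis(benzyloxy)phenyl]-4-hydroxy-5-(3-hydroxy-3-methylbutyl)-6-methoxy-1-benzofuran-3-carbaldehyde
Product: 18 2-(2,4-dihydroxyphenyl)-4-hydroxy-5-(3-hydroxy-3-methylbutyl)-6-methoxy-1-benzofuran-3-carbaldehyde (the target)
Conditions: H2 (1 atm), 10% Pd/C, EtOAc/MeOH, rt
Reagents that add atoms: none
Why: Catalytic hydrogenolysis of the two benzyl aryl ethers under neutral conditions, which the push-pull (vinylogous ester type) 3-formyl group and the tertiary alcohol survive at 1 atm and rt.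

**Compound list**

1 | 5-methoxyresorcinol | COc1cc(O)cc(O)c1 | starting material
2 | 1-methoxy-3,5-bis(methoxymethoxy)benzene | COCOc1cc(OC)cc(OCOC)c1 | intermediate
3 | [4-methoxy-2,6-bis(methoxymethoxy)phenyl]lithium | [Li]c1c(OCOC)cc(OC)cc1OCOC | intermediate (not isolated)
4 | 4-methoxy-2,6-bis(methoxymethoxy)benzaldehyde | COCOc1cc(OC)cc(OCOC)c1C=O | intermediate
5 | 1-[2,4-bis(benzyloxy)phenyl]ethan-1-one | CC(=O)c1ccc(OCc2ccccc2)cc1OCc1ccccc1 | starting material
6 | 1-[2,4-bis(benzyloxy)phenyl]-3-hydroxy-3-[4-methoxy-2,6-bis(methoxymethoxy)phenyl]propan-1-one (racemic) | COCOc1cc(OC)cc(OCOC)c1C(O)CC(=O)c1ccc(OCc2ccccc2)cc1OCc1ccccc1 | intermediate (not isolated)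
7 | (E)-1-[2,4-bis(benzyloxy)phenyl]-3-[4-methoxy-2,6-bis(methoxymethoxy)phenyl]prop-2-en-1-one | COCOc1cc(OC)cc(OCOC)c1/C=C/C(=O)c1ccc(OCc2ccccc2)cc1OCc1ccccc1 | intermediate
8 | 1-[2,4-bis(benzyloxy)phenyl]-3,3-dimethoxy-2-[4-methoxy-2,6-bis(methoxymethoxy)phenyl]propan-1-one (racemic) | COCOc1cc(OC)cc(OCOC)c1C(C(OC)OC)C(=O)c1ccc(OCc2ccccc2)cc1OCc1ccccc1 | intermediate
9 | [2,4-bis(benzyloxy)phenyl](4-hydroxy-2,6-dimethoxy-2,3-dihydro-1-benzofuran-3-yl)methanone (racemic mixture of diastereomers) | COC1Oc2cc(OC)cc(O)c2C1C(=O)c1ccc(OCc2ccccc2)cc1OCc1ccccc1 | intermediate (not isolated)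
10 | 2-[2,4-bis(benzyloxy)phenyl]-4-hydroxy-6-methoxy-1-benzofuran-3-carbaldehyde | COc1cc2oc(-c3ccc(OCc4ccccc4)cc3OCc3ccccc3)c(C=O)c2c(O)c1 | intermediate
11 | 2-methylbut-3-en-2-ol | C=CC(C)(C)O | starting material
12 | lithium 2-methylbut-3-en-2-olate | [Li]OC(C)(C)C=C | intermediate (not isolated)
13 | methyl 2-methylbut-3-en-2-yl carbonate | COC(=O)OC(C)(C)C=C | intermediate
14 | 2-[2,4-bis(benzyloxy)phenyl]-6-methoxy-4-[(2-methylbut-3-en-2-yl)oxy]-1-benzofuran-3-carbaldehyde | COc1cc2oc(-c3ccc(OCc4ccccc4)cc3OCc3ccccc3)c(C=O)c2c(OC(C)(C)C=C)c1 | intermediate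
15 | 2-[2,4-bis(benzyloxy)phenyl]-6-methoxy-5-(3-methylbut-2-en-1-yl)-4-oxo-4,5-dihydro-1-benzofuran-3-carbaldehyde (racemic) | CC(C)=CCC1C(=O)C2=C(OC(=C2C=O)c2ccc(OCc3ccccc3)cc2OCc2ccccc2)C=C1OC | intermediate (not isolated)
16 | 2-[2,4-bis(benzyloxy)phenyl]-4-hydroxy-6-methoxy-5-(3-methylbut-2-en-1-yl)-1-benzofuran-3-carbaldehyde | COc1cc2oc(-c3ccc(OCc4ccccc4)cc3OCc3ccccc3)c(C=O)c2c(O)c1CC=C(C)C | intermediate
17 | 2-[2,4-bis(benzyloxy)phenyl]-4-hydroxy-5-(3-hydroxy-3-methylbutyl)-6-methoxy-1-benzofuran-3-carbaldehyde | COc1cc2oc(-c3ccc(OCc4ccccc4)cc3OCc3ccccc3)c(C=O)c2c(O)c1CCC(C)(C)O | intermediate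
18 | 2-(2,4-dihydroxyphenyl)-4-hydroxy-5-(3-hydroxy-3-methylbutyl)-6-methoxy-1-benzofuran-3-carbaldehyde | COc1cc2oc(-c3ccc(O)cc3O)c(C=O)c2c(O)c1CCC(C)(C)O | target

**Step count and risks**

Total step count: 10 (steps 1–10).
Longest linear sequence: 9 steps, from 1 to 18 through steps 1–5 and 7–10; step 6 is a one-step side branch.

The three steps most likely to fail are steps 4, 5 and 7.

Step 4 (oxidative aryl shift). The very electron-rich ring B could be over-oxidized by trivalent thallium, or the nitric acid formed could strip a MOM group before migration. The fallback sets out from 7 and comes back at 8, reaching the same skeleton by acyl migration instead of aryl migration. Weitz–Scheffer epoxidation of 7 (H2O2, NaOH, MeOH/THF) gives racemic trans-[2,4-bis(benzyloxy)phenyl]{3-[4-methoxy-2,6-bis(methoxymethoxy)phenyl]oxiran-2-yl}methanone F1. BF3·OEt2 (CH2Cl2, −78 °C) opens the epoxide at the benzylic carbon and triggers a Meinwald-type 1,2-acyl shift to 3-[2,4-bis(benzyloxy)phenyl]-2-[4-methoxy-2,6-bis(methoxymethoxy)phenyl]-3-oxopropanal F2. Acetalization of its aldehyde with HC(OMe)3/MeOH and catalytic PPTS gives 8.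

Step 5 (furan closure). The cyclic acetal 9 can lose methanol instead of reopening, which would give the isomeric 3-aroylbenzofuran with no substituent at C2. The fallback sets out from 8 and comes back at 10, with the aldehyde carbon locked so that only the ketone can be attacked. Transthioacetalization of 8 with propane-1,3-dithiol (catalytic Zn(OTf)2 or p-TsOH, CH2Cl2), which also removes the MOM groups, gives 1-[2,4-bis(benzyloxy)phenyl]-2-(2,6-dihydroxy-4-methoxyphenyl)-2-(1,3-dithian-2-yl)ethan-1-one F3. Its dithiane does not ionize under Brønsted acid, so cyclodehydration (p-TsOH, toluene, 80 °C) closes onto the ketone and gives 2-[2,4-bis(benzyloxy)phenyl]-3-(1,3-dithian-2-yl)-6-methoxy-1-benzofuran-4-ol F4. Dithiane removal with MeI and CaCO3 in aqueous MeCN returns 10.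

Step 7 (tertiary ether on the hindered C4 phenol). The phenol is hydrogen-bonded to the aldehyde and flanked by the ring fusion, so allylation may be slow or may give the linear prenyl ether, which cannot place a prenyl group at C5 by Claisen rearrangement. The fallback sets out from 10 and comes back at the target 18, bypassing 13–17 by C–H iodination and Heck coupling. Iodination ortho to the hydrogen-bonded phenol (BnNMe3ICl2, CaCO3, CH2Cl2/MeOH) gives 2-[2,4-bis(benzyloxy)phenyl]-4-hydroxy-5-iodo-6-methoxy-1-benzofuran-3-carbaldehyde F5; the C5 selectivity over C7 is argued by analogy with chelated 5-hydroxy-7-alkoxyflavones and is the weak point of this fallback. Heck coupling of F5 with 11 (Pd(OAc)2, n-Bu4NCl, NaHCO3, DMF, 80 °C) gives 2-[2,4-bis(benzyloxy)phenyl]-4-hydroxy-5-[(E)-3-hydroxy-3-methylbut-1-en-1-yl]-6-methoxy-1-benzofuran-3-carbaldehyde F6. One hydrogenation (H2, 10% Pd/C, EtOAc/MeOH) saturates the alkene and removes both benzyl groups to give 18.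

**Further compounds**

F1 | step 4 | trans-[2,4-bis(benzyloxy)phenyl]{3-[4-methoxy-2,6-bis(methoxymethoxy)phenyl]oxiran-2-yl}methanone (racemic, one enantiomer drawn) | COCOc1cc(OC)cc(OCOC)c1[C@@H]1O[C@H]1C(=O)c1ccc(OCc2ccccc2)cc1OCc1ccccc1
F2 | step 4 | 3-[2,4-bis(benzyloxy)phenyl]-2-[4-methoxy-2,6-bis(methoxymethoxy)phenyl]-3-oxopropanal (racemic) | COCOc1cc(OC)cc(OCOC)c1C(C=O)C(=O)c1ccc(OCc2ccccc2)cc1OCc1ccccc1
F3 | step 5 | 1-[2,4-bis(benzyloxy)phenyl]-2-(2,6-dihydroxy-4-methoxyphenyl)-2-(1,3-dithian-2-yl)ethan-1-one (racemic) | COc1cc(O)c(C(C2SCCCS2)C(=O)c2ccc(OCc3ccccc3)cc2OCc2ccccc2)c(O)c1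
F4 | step 5 | 2-[2,4-bis(benzyloxy)phenyl]-3-(1,3-dithian-2-yl)-6-methoxy-1-benzofuran-4-ol | COc1cc2oc(-c3ccc(OCc4ccccc4)cc3OCc3ccccc3)c(C3SCCCS3)c2c(O)c1
F5 | step 7 | 2-[2,4-bis(benzyloxy)phenyl]-4-hydroxy-5-iodo-6-methoxy-1-benzofuran-3-carbaldehyde | COc1cc2oc(-c3ccc(OCc4ccccc4)cc3OCc3ccccc3)c(C=O)c2c(O)c1I
F6 | step 7 | 2-[2,4-bis(benzyloxy)phenyl]-4-hydroxy-5-[(E)-3-hydroxy-3-methylbut-1-en-1-yl]-6-methoxy-1-benzofuran-3-carbaldehyde | COc1cc2oc(-c3ccc(OCc4ccccc4)cc3OCc3ccccc3)c(C=O)c2c(O)c1/C=C/C(C)(C)O
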